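Everything rests on cutting rings B and C away from a fully substituted ring A at the C1–C13 single bond and the C3=C4 double bond. The feature used is C10, the single methine common to rings A, B and C, whose neighbours C5 and C9 are both quaternary: ring A can carry an (E)-enal on C10, a C13-alkylated β-keto ester on C9 and an α-phosphono spiro-lactone on C5. Mild base then triggers a 6-exo Michael addition (ring C, C1 and quaternary C13) and, on the aldehyde thus released, an intramolecular Horner–Wadsworth–Emmons olefination (ring B with the conjugated lactone) in one flask. Ring A comes from a catalytic asymmetric Diels–Alder reaction.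

Key step: step 23

Numbering used: ring A = C5–C10, ring B = C1–C5 + C10, ring C = C9, C11, C12, C13, C1, C10; C17 = CH3 on C8; C18/C19 = C=O and OCH2 of the lactone on C4/C5; C20 = CH3 on C9; C14, C15, C16 = spiro-lactone on C13. "Upper face" is the face of ring A that carries C19 and C20.

Remark on the chemistry (assumption): the sense of induction in step 7 is assigned from the square-planar chelate model of bis(oxazoline) complexes of divalent copper with N-acyl oxazolidinones; the enantiomeric ligand is equally available should the first run show the opposite sense. Compounds 16–35 are C4 epimer mixtures, 31–35 also C13 mixtures, 39 and 40 C15 mixtures; all converge.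

Step 1
Reactants: 1 (E)-crotonaldehyde; 2 dimethyl succinate
Product: 3 (3E,5E)-3-(methoxycarbonyl)hepta-3,5-dienoic acid
Conditions: KOt-Bu (1.1 equiv), t-BuOH/THF, 0 °C to rt; aq. HCl
Reagents that add atoms: none
Why: Stobbe condensation: the succinate enolate adds 1,2 to the aldehyde, the alkoxide lactonises onto the distal ester and E1cB opening of the paraconate gives the half-ester, with the new C5=C6 bond formed in the thermodynamically preferred (E) geometry (chain cis to CH2CO2H, ester trans).

Step 2
Reactants: 3 (3E,5E)-3-(methoxycarbonyl)hepta-3,5-dienoic acid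
Product: 5 (4E)-4-[(2E)-but-2-en-1-ylidene]dihydrofuran-2(3H)-one, via hydroxy acid 4 (not isolated)
Conditions: i-Bu2AlH (3.5 equiv), THF/toluene, −78 °C; 1 M HCl; TsOH·H2O (cat.), CH2Cl2, rt
Reagents that add atoms: none
Why: Chemoselective ester reduction then lactonisation: the first hydride equivalent turns the acid into an aluminium carboxylate that is not reduced at −78 °C, the dienoate is reduced 1,2 to the allylic alcohol, and acid closes the γ-lactone without touching either double-bond geometry, so C19 stays trans to C7.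

Step 3
Reactants: 6 mesaconic acid
Product: 7 (2E)-4-methoxy-2-methyl-4-oxobut-2-enoic acid
Conditions: MeOH, H2SO4 (cat.), rt
Reagents that add atoms: methanol, CO
Why: Fischer esterification is markedly faster at the carboxyl on the unsubstituted alkene carbon than at the one flanked by the α-methyl group, which gives the 4-monoester.

Step 4
Reactants: 7 (2E)-4-methoxy-2-methyl-4-oxobut-2-enoic acid
Product: 8 1-tert-butyl 4-methyl (2E)-2-methylbut-2-enedioate
Conditions: Cl3CC(=NH)Ot-Bu (2 equiv), BF3·OEt2 (cat.), CH2Cl2/cyclohexane, rt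
Reagents that add atoms: tert-butyl 2,2,2-trichloroacetimidate, CC(C)(C)OC(=N)C(Cl)(Cl)Cl
Why: Acid-catalysed O-alkylation of the remaining hindered carboxyl by the trichloroacetimidate (tert-butyl cation transfer) esterifies without base, so the (E)-alkene cannot isomerise.

Step 5
Reactants: 8 1-tert-butyl 4-methyl (2E)-2-methylbut-2-enedioate
Product: 9 (2E)-4-tert-butoxy-3-methyl-4-oxobut-2-enoic acid
Conditions: LiOH·H2O (1.05 equiv), THF/H2O, 0 °C; 1 M HCl
Reagents that add atoms: lithium hydroxide, [Li+].[OH-]
Why: Saponification by acyl substitution distinguishes the unhindered methyl ester from the tert-butyl ester, which is inert to hydroxide at 0 °C.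

Step 6
Reactants: 9 (2E)-4-tert-butoxy-3-methyl-4-oxobut-2-enoic acid
Product: 11 tert-butyl (2E)-2-methyl-4-oxo-4-(2-oxo-1,3-oxazolidin-3-yl)but-2-enoate, via mixed pivalic anhydride 10 (not isolated)
Conditions: t-BuCOCl, Et3N, THF, −20 °C; then oxazolidin-2-one, LiCl, rt
Reagents that add atoms: oxazolidin-2-one, O=C1NCCO1
Why: N-acylation through the mixed pivalic anhydride: the LiCl-activated oxazolidinone attacks the less hindered carbonyl of the anhydride under conditions mild enough to keep the (E) geometry.

Step 7
Reactants: 5 (4E)-4-[(2E)-but-2-en-1-ylidene]dihydrofuran-2(3H)-one; 11 tert-butyl (2E)-2-methyl-4-oxo-4-(2-oxo-1,3-oxazolidin-3-yl)but-2-enoate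
Product: 12 ring A Diels–Alder adduct (C5 spiro-lactone; C10 imide; C9 tert-butyl ester; C6=C7)
Conditions: [Cu((R,R)-t-Bu-box)](SbF6)2 (10 mol %), CH2Cl2, −20 °C to rt; t-Bu-box = 2,2'-(propane-2,2-diyl)bis(4-tert-butyl-4,5-dihydro-1,3-oxazole)
Reagents that add atoms: none
Why: Diels–Alder reaction catalysed by the bis(oxazoline) complex of divalent copper: two-point binding of the imide lowers the LUMO and puts its larger coefficient on C9, which bonds to the less substituted diene terminus C8 while C10 bonds to C5; the imide sits endo and so ends cis to the two outside diene substituents C17 and C19, the (E)-dienophile keeps C20 cis to C1, and the (R,R)-ligand shields the Re face at C10 so that the diene adds to its Si face, which sets C5, C8, C9 and C10 in one step.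

Step 8
Reactants: 12 ring A Diels–Alder adduct
Product: 13 ring A C1 alcohol
Conditions: NaBH4 (4 equiv), THF/H2O (4:1), 0 °C to rt
Reagents that add atoms: none
Why: Borohydride reduction of the N-acyl oxazolidinone: the exocyclic imide carbonyl is far more electrophilic than the γ-lactone and the tert-butyl ester, which survive in wet THF, and no stereocentre is touched (the alcohol is silylated at once to prevent translactonisation).

Step 9
Reactants: 13 ring A C1 alcohol
Product: 14 ring A C1 TBDPS ether
Conditions: t-BuPh2SiCl, imidazole, DMF, rt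
Reagents that add atoms: tert-butyl(chloro)diphenylsilane, CC(C)(C)[Si](Cl)(c1ccccc1)c1ccccc1
Why: Standard silylation of a primary alcohol; the TBDPS ether is chosen because it survives amide base, borane, hydride and CF3CO2H later.

Step 10
Reactants: 14 ring A C1 TBDPS ether
Product: 16 ring A C4 phosphono-lactone, via lactone enol phosphate 15 (not isolated)
Conditions: LiN(i-Pr)2 (1.1 equiv), THF, −78 °C; ClP(O)(OEt)2; LiN(i-Pr)2 (2.2 equiv), −78 to 0 °C; AcOH
Reagents that add atoms: diethyl chlorophosphate, CCOP(=O)(Cl)OCC
Why: Lactone α-phosphonylation by the enol phosphate to α-phosphono lactone rearrangement: C4 is the only enolisable position, its enolate is O-phosphorylated, and excess amide base metalates the ketene acetal phosphate at C4 and drives the 1,3 O-to-C phosphoryl shift to the stabilised phosphono-enolate (the C4 configuration is irrelevant).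

Step 11
Reactants: 16 ring A C4 phosphono-lactone
Product: 18 ring A C7 alcohol (C7 epimers), via C7 alkylborane 17 (not isolated)
Conditions: BH3·THF, THF, 0 °C to rt; NaBO3·4H2O, H2O, rt
Reagents that add atoms: sodium perborate, [Na+].[O-]OB=O
Why: Hydroboration–oxidation: boron goes to C7, the alkene carbon remote from the quaternary spiro centre C5, and perborate oxidises the C–B bond under conditions that spare the phosphono-lactone; the C7 configuration is erased in the next step.

Step 12
Reactants: 18 ring A C7 alcohol (C7 epimers)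
Product: 19 ring A C7 ketone
Conditions: Dess–Martin periodinane, NaHCO3, CH2Cl2, rt
Reagents that add atoms: none
Why: Dess–Martin oxidation of a secondary alcohol under buffered conditions that neither epimerise C8 (its methyl is already equatorial) nor touch the phosphonate.

Step 13
Reactants: 19 ring A C7 ketone
Product: 20 ring A 7-axial alcohol
Conditions: LiBH(s-Bu)3 (2.2 equiv), THF, −78 °C; aq. NH4Cl
Reagents that add atoms: none
Why: Diastereoselective ketone reduction: in the ring A chair C19 and C20 are both axial on the upper face and block axial delivery, so the bulky trialkylborohydride attacks equatorially from the lower face and sets C7 with the hydroxyl axial on the upper face, cis to C17, C19 and C20.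

Step 14
Reactants: 20 ring A 7-axial alcohol
Product: 21 ring A 7-acetate tert-butyl ester
Conditions: Ac2O, DMAP, pyridine, 40 °C
Reagents that add atoms: acetic anhydride, CC(=O)OC(C)=O
Why: DMAP-catalysed acylation of the hindered axial alcohol proceeds with retention at C7.

Step 15
Reactants: 21 ring A 7-acetate tert-butyl ester
Product: 22 ring A C9 carboxylic acid
Conditions: CF3CO2H/CH2Cl2 (1:4), 0 °C to rt
Reagents that add atoms: none
Why: Acidolysis of the tert-butyl ester (loss of isobutene) leaves the acetate, the lactone, the phosphonate and the TBDPS ether intact.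

Step 16
Reactants: 22 ring A C9 carboxylic acid
Product: 24 ring A C9 diazomethyl ketone, via acid chloride 23 (not isolated)
Conditions: Me2C=C(Cl)NMe2, CH2Cl2, 0 °C to rt; CH2N2 (excess), Et2O, 0 °C
Reagents that add atoms: diazomethane, C=[N+]=[N-]
Why: First half of the Arndt–Eistert homologation: the neutral chloroenamine converts the hindered acid to its chloride without attacking the phosphonate, and excess diazomethane is C-acylated and scavenges HCl, giving the diazoketone with C9 untouched.

Step 17
Reactants: 24 ring A C9 diazomethyl ketone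
Product: 26 ring A C9 acetic acid (C11–C12), via ketene 25 (not isolated)
Conditions: hν (365 nm), THF/H2O (4:1), rt
Reagents that add atoms: water, O
Why: Photochemical Wolff rearrangement: loss of N2 and 1,2-shift of the quaternary C9 with retention give the ketene, which water captures, so the diazomethane carbon becomes C11 and the former carboxyl carbon C12.

Step 18
Reactants: 26 ring A C9 acetic acid (C11–C12); 27 Meldrum's acid
Product: 29 ring A β-keto tert-butyl ester, via acyl Meldrum's acid 28 (not isolated)
Conditions: EDC·HCl, DMAP, CH2Cl2, 0 °C to rt; then t-BuOH, toluene, 90 °C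
Reagents that add atoms: tert-butanol, CC(C)(C)O
Why: C-acylation of Meldrum's acid by the carbodiimide-activated acid, then thermal fragmentation to the acylketene (loss of acetone and CO2), which tert-butanol traps as the β-keto ester (Meldrum's acid supplies C13 and C16).

Step 19
Reactants: 29 ring A β-keto tert-butyl ester; 30 bromoacetaldehyde dimethyl acetal
Product: 31 C13-(2,2-dimethoxyethyl) β-keto ester
Conditions: Cs2CO3 (1.1 equiv), n-Bu4NI (10 mol %), DMF, 60 °C
Reagents that add atoms: none
Why: C-alkylation of a β-keto ester: one equivalent of carbonate deprotonates only C13–H (several pKa units below the C4 phosphonate), iodide catalysis activates the sluggish bromoacetal, and the soft caesium enolate alkylates on carbon; C13 forms as a labile mixture that is planarised again in step 23.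

Step 20
Reactants: 31 C13-(2,2-dimethoxyethyl) β-keto ester
Product: 32 C1 alcohol of the alkylated β-keto ester
Conditions: n-Bu4NF/AcOH (1:1), THF, 0 °C to rt
Reagents that add atoms: none
Why: Fluoride cleavage of the silyl ether, buffered with acetic acid so that no free alkoxide can start a retro-Claisen cleavage through the C12 hemiketal or attack a lactone.

Step 21
Reactants: 32 C1 alcohol of the alkylated β-keto ester
Product: 33 C1 aldehyde
Conditions: Dess–Martin periodinane, NaHCO3, CH2Cl2, 0 °C to rt
Reagents that add atoms: none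
Why: Dess–Martin oxidation to the aldehyde under buffered conditions that do not enolise the β-keto ester; C10 keeps its configuration because the formyl group is already equatorial between two quaternary carbons.

Step 22
Reactants: 33 C1 aldehyde; 34 (triphenylphosphoranylidene)acetaldehyde
Product: 35 (E)-enal cascade precursor
Conditions: toluene, 80 °C (1.2 equiv of 34)
Reagents that add atoms: none
Why: Wittig olefination with a stabilised ylide gives the (E)-enal; the conjugated product aldehyde is less reactive than the starting aldehyde and only a small excess of ylide is used, which limits a second homologation.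

Step 23
Reactants: 35 (E)-enal cascade precursor
Product: 37 tetracyclic keto ester acetal, via Michael adduct aldehyde 36 (not isolated)
Conditions: DBU (0.3 equiv), MeCN, rt; then Cs2CO3 (2 equiv), rt to 40 °C
Reagents that add atoms: none
Why: DBU deprotonates only the β-keto ester, and the C13 enolate adds 6-exo-trig to C1 of the (E)-enal through a chair in which the C9 and C10 arms stay equatorial on ring A, closing ring C; carbonate then generates the C4 phosphonate carbanion, which attacks the liberated C3 aldehyde and loses diethyl phosphate to form C3=C4, closing ring B as a six-membered ring whose cis alkene is conjugated with C18=O. The closest known reaction type is the domino Michael/intramolecular Horner–Wadsworth–Emmons annulation of 1,3-dicarbonyl donors with enals. At C1, C2 of the enal takes the equatorial site of the forming chair because the axial alternative runs into axial C20, so H1 ends on the C19/C20 face and both new ring fusions are trans. At C13, the Michael step is reversible under DBU and the adduct with the smaller ester axial and the dimethoxyethyl chain equatorial is the more stable one, and carbonate is added only after equilibration so that the irreversible olefination drains this adduct without a chelating cation. The required order of events is secured by the substrate: C13–H is the most acidic site, the C12 carbonyl is masked as its enolate against the C4 carbanion, and olefination of the intact (E)-enal would need a trans double bond in a six-membered ring.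

Step 24
Reactants: 37 tetracyclic keto ester acetal
Product: 39 tetracyclic spiro pseudo-acid (5-hydroxy lactone), via aldehydo acid 38 (not isolated)
Conditions: CF3CO2H/CH2Cl2/H2O (10:10:1), 0 °C to rt
Reagents that add atoms: water, O
Why: Aqueous acid cleaves the tert-butyl ester and hydrolyses the dimethyl acetal, and the γ-aldehydo acid closes to the five-membered pseudo-acid; C13 is quaternary, so neither epimerisation nor furan formation is possible.

Step 25
Reactants: 39 tetracyclic spiro pseudo-acid (5-hydroxy lactone)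
Product: 41 tetracyclic spiro enol lactone, via acetoxy lactone 40 (not isolated)
Conditions: Ac2O, NaOAc, 120 °C
Reagents that add atoms: none
Why: Enol-lactonisation: the lactol is O-acetylated and the acylal loses acetic acid on heating (only C14 carries a β-hydrogen), giving the 3,3-disubstituted 2(3H)-furanone, which cannot tautomerise.

Step 26
Reactants: 41 tetracyclic spiro enol lactone
Product: 42 CNP0308057.1
Conditions: dimethyldioxirane, acetone, −20 to 0 °C
Reagents that add atoms: dimethyldioxirane, CC1(C)OO1
Why: Dioxirane epoxidation of the electron-rich enol-lactone double bond in preference to the electron-poor C3=C4 alkene; the spiro ring stands perpendicular to ring C and its face turned to C1 is screened by the C2 methylene, so oxygen should be delivered from the face next to the flat C12 carbonyl, setting C14 and C15 together as the cis-epoxide.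

Compound list

1 | (E)-but-2-enal, crotonaldehyde (supplies C6, C7, C8, C17) | C/C=C/C=O | starting material
2 | dimethyl succinate (supplies C4, C5, C18, C19) | COC(=O)CCC(=O)OC | starting material
3 | (3E,5E)-3-(methoxycarbonyl)hepta-3,5-dienoic acid | C/C=C/C=C(\CC(=O)O)C(=O)OC | intermediate
4 | (3E,5E)-3-(hydroxymethyl)hepta-3,5-dienoic acid | C/C=C/C=C(\CC(=O)O)CO | intermediate
5 | (4E)-4-[(2E)-but-2-en-1-ylidene]dihydrofuran-2(3H)-one; ring CH2O (C19) trans and ring CH2C=O (C4) cis to the butenyl chain | C/C=C/C=C1\CC(=O)OC1 | intermediate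
6 | mesaconic acid, (2E)-2-methylbut-2-enedioic acid (supplies C1, C9, C10, C12, C20) | OC(=O)/C=C(\C)C(=O)O | starting material
7 | (2E)-4-methoxy-2-methyl-4-oxobut-2-enoic acid | COC(=O)/C=C(\C)C(=O)O | intermediate
8 | 1-tert-butyl 4-methyl (2E)-2-methylbut-2-enedioate | COC(=O)/C=C(\C)C(=O)OC(C)(C)C | intermediate
9 | (2E)-4-tert-butoxy-3-methyl-4-oxobut-2-enoic acid | CC(C)(C)OC(=O)/C(C)=C/C(=O)O | intermediate
10 | mixed anhydride of 9 with pivalic acid | CC(C)(C)OC(=O)/C(C)=C/C(=O)OC(=O)C(C)(C)C | intermediate
11 | tert-butyl (2E)-2-methyl-4-oxo-4-(2-oxo-1,3-oxazolidin-3-yl)but-2-enoate | CC(C)(C)OC(=O)/C(C)=C/C(=O)N1CCOC1=O | intermediate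
12 | Diels–Alder adduct: ring A cyclohexene (C6=C7) spiro-fused at C5 to the γ-lactone; C19, C1 (N-acyl oxazolidinone on C10), C20 and C17 all on the upper face, CO2t-Bu on C9 and lactone C4 on the lower face | C1=C[C@]2(COC(=O)C2)[C@H](C(=O)N3CCOC3=O)[C@@](C)(C(=O)OC(C)(C)C)[C@@H]1C | intermediate
13 | C1 primary alcohol (CH2OH on C10) of the ring A cyclohexene | C1=C[C@]2(COC(=O)C2)[C@H](CO)[C@@](C)(C(=O)OC(C)(C)C)[C@@H]1C | intermediate
14 | C1 tert-butyldiphenylsilyl ether of 13 | C1=C[C@]2(COC(=O)C2)[C@H](CO[Si](c3ccccc3)(c3ccccc3)C(C)(C)C)[C@@](C)(C(=O)OC(C)(C)C)[C@@H]1C | intermediate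
15 | lactone enol phosphate (C4=C18 ketene acetal diethyl phosphate) of 14 | C1=C[C@]2(COC(OP(=O)(OCC)OCC)=C2)[C@H](CO[Si](c3ccccc3)(c3ccccc3)C(C)(C)C)[C@@](C)(C(=O)OC(C)(C)C)[C@@H]1C | intermediate
16 | C4 diethylphosphono lactone of 14 (C4 epimers) | C1=C[C@]2(COC(=O)C2P(=O)(OCC)OCC)[C@H](CO[Si](c3ccccc3)(c3ccccc3)C(C)(C)C)[C@@](C)(C(=O)OC(C)(C)C)[C@@H]1C | intermediate
17 | C7 alkylborane from 16 | BC1C[C@]2(COC(=O)C2P(=O)(OCC)OCC)[C@H](CO[Si](c3ccccc3)(c3ccccc3)C(C)(C)C)[C@@](C)(C(=O)OC(C)(C)C)[C@@H]1C | intermediate
18 | C7 alcohol, saturated ring A (C7 epimers) | OC1C[C@]2(COC(=O)C2P(=O)(OCC)OCC)[C@H](CO[Si](c3ccccc3)(c3ccccc3)C(C)(C)C)[C@@](C)(C(=O)OC(C)(C)C)[C@@H]1C | intermediate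
19 | C7 ketone | O=C1C[C@]2(COC(=O)C2P(=O)(OCC)OCC)[C@H](CO[Si](c3ccccc3)(c3ccccc3)C(C)(C)C)[C@@](C)(C(=O)OC(C)(C)C)[C@@H]1C | intermediate
20 | C7 alcohol with the hydroxyl axial on the upper face (cis to C17, C19, C20) | O[C@@H]1C[C@]2(COC(=O)C2P(=O)(OCC)OCC)[C@H](CO[Si](c3ccccc3)(c3ccccc3)C(C)(C)C)[C@@](C)(C(=O)OC(C)(C)C)[C@@H]1C | intermediate
21 | 7-acetate of 20 (C9 tert-butyl ester, C4 phosphonate, C1 silyl ether) | CC(=O)O[C@@H]1C[C@]2(COC(=O)C2P(=O)(OCC)OCC)[C@H](CO[Si](c3ccccc3)(c3ccccc3)C(C)(C)C)[C@@](C)(C(=O)OC(C)(C)C)[C@@H]1C | intermediate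
22 | C9 carboxylic acid | CC(=O)O[C@@H]1C[C@]2(COC(=O)C2P(=O)(OCC)OCC)[C@H](CO[Si](c3ccccc3)(c3ccccc3)C(C)(C)C)[C@@](C)(C(=O)O)[C@@H]1C | intermediate
23 | C9 acid chloride | CC(=O)O[C@@H]1C[C@]2(COC(=O)C2P(=O)(OCC)OCC)[C@H](CO[Si](c3ccccc3)(c3ccccc3)C(C)(C)C)[C@@](C)(C(=O)Cl)[C@@H]1C | intermediate
24 | C9 diazomethyl ketone | CC(=O)O[C@@H]1C[C@]2(COC(=O)C2P(=O)(OCC)OCC)[C@H](CO[Si](c3ccccc3)(c3ccccc3)C(C)(C)C)[C@@](C)(C(=O)C=[N+]=[N-])[C@@H]1C | intermediate
25 | C9 ketene (C11=C12=O) | CC(=O)O[C@@H]1C[C@]2(COC(=O)C2P(=O)(OCC)OCC)[C@H](CO[Si](c3ccccc3)(c3ccccc3)C(C)(C)C)[C@@](C)(C=C=O)[C@@H]1C | intermediate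
26 | homologated acid, C9–C11H2–C12O2H | CC(=O)O[C@@H]1C[C@]2(COC(=O)C2P(=O)(OCC)OCC)[C@H](CO[Si](c3ccccc3)(c3ccccc3)C(C)(C)C)[C@@](C)(CC(=O)O)[C@@H]1C | intermediate
27 | Meldrum's acid, 2,2-dimethyl-1,3-dioxane-4,6-dione (supplies C13, C16) | CC1(C)OC(=O)CC(=O)O1 | starting material
28 | 5-acyl Meldrum's acid from 26 | CC(=O)O[C@@H]1C[C@]2(COC(=O)C2P(=O)(OCC)OCC)[C@H](CO[Si](c3ccccc3)(c3ccccc3)C(C)(C)C)[C@@](C)(CC(=O)C4C(=O)OC(C)(C)OC4=O)[C@@H]1C | intermediate
29 | ring A β-keto tert-butyl ester, C9–C11H2–C12(=O)–C13H2–C16O2t-Bu | CC(=O)O[C@@H]1C[C@]2(COC(=O)C2P(=O)(OCC)OCC)[C@H](CO[Si](c3ccccc3)(c3ccccc3)C(C)(C)C)[C@@](C)(CC(=O)CC(=O)OC(C)(C)C)[C@@H]1C | intermediate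
30 | bromoacetaldehyde dimethyl acetal, 2-bromo-1,1-dimethoxyethane (supplies C14, C15) | COC(CBr)OC | starting material
31 | β-keto ester alkylated at C13 with CH2CH(OMe)2 (C13 epimers) | CC(=O)O[C@@H]1C[C@]2(COC(=O)C2P(=O)(OCC)OCC)[C@H](CO[Si](c3ccccc3)(c3ccccc3)C(C)(C)C)[C@@](C)(CC(=O)C(CC(OC)OC)C(=O)OC(C)(C)C)[C@@H]1C | intermediate
32 | C1 alcohol of 31 | CC(=O)O[C@@H]1C[C@]2(COC(=O)C2P(=O)(OCC)OCC)[C@H](CO)[C@@](C)(CC(=O)C(CC(OC)OC)C(=O)OC(C)(C)C)[C@@H]1C | intermediate
33 | C1 aldehyde (CHO on C10) | CC(=O)O[C@@H]1C[C@]2(COC(=O)C2P(=O)(OCC)OCC)[C@H](C=O)[C@@](C)(CC(=O)C(CC(OC)OC)C(=O)OC(C)(C)C)[C@@H]1C | intermediate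
34 | (triphenylphosphoranylidene)acetaldehyde (supplies C2, C3) | O=CC=P(c1ccccc1)(c1ccccc1)c1ccccc1 | starting material
35 | cascade precursor: ring A with (E)-enal on C10, alkylated β-keto ester arm on C9 and phosphono spiro-lactone on C5 | CC(=O)O[C@@H]1C[C@]2(COC(=O)C2P(=O)(OCC)OCC)[C@H](/C=C/C=O)[C@@](C)(CC(=O)C(CC(OC)OC)C(=O)OC(C)(C)C)[C@@H]1C | intermediate
36 | Michael adduct: rings A and C trans-fused, CH2CHO (C2, C3) equatorial on C1, C13 quaternary (ester axial), phosphono-lactone intact | CC(=O)O[C@@H]1C[C@]2(COC(=O)C2P(=O)(OCC)OCC)[C@@H]3[C@@H](CC=O)[C@@](CC(OC)OC)(C(=O)OC(C)(C)C)C(=O)C[C@@]3(C)[C@@H]1C | intermediate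
37 | tetracycle: rings A, B, C and the C3=C4 conjugated spiro-lactone; C13 with axial CO2t-Bu and equatorial CH2CH(OMe)2; H1 on the upper face | CC(=O)O[C@@H]1C[C@@]23COC(=O)C2=CC[C@@H]2[C@@H]3[C@@](C)(CC(=O)[C@]2(CC(OC)OC)C(=O)OC(C)(C)C)[C@@H]1C | intermediate
38 | C15 aldehyde C16 carboxylic acid | CC(=O)O[C@@H]1C[C@@]23COC(=O)C2=CC[C@@H]2[C@@H]3[C@@](C)(CC(=O)[C@]2(CC=O)C(=O)O)[C@@H]1C | intermediate
39 | spiro 5-hydroxy-γ-lactone on C13 (pseudo-acid, C15 epimers) | CC(=O)O[C@@H]1C[C@@]23COC(=O)C2=CC[C@@H]2[C@@H]3[C@@](C)(CC(=O)[C@]23C(=O)OC(O)C3)[C@@H]1C | intermediate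
40 | spiro 5-acetoxy-γ-lactone on C13 | CC(=O)O[C@@H]1C[C@@]23COC(=O)C2=CC[C@@H]2[C@@H]3[C@@](C)(CC(=O)[C@]23C(=O)OC(OC(C)=O)C3)[C@@H]1C | intermediate
41 | spiro enol lactone (C14=C15) on C13 | CC(=O)O[C@@H]1C[C@@]23COC(=O)C2=CC[C@@H]2[C@@H]3[C@@](C)(CC(=O)[C@]23C(=O)OC=C3)[C@@H]1C | intermediate
42 | CNP0308057.1: C14–C15 epoxide of 41 with the oxygen on the lactone face next to C12 | CC(=O)O[C@@H]1C[C@@]23COC(=O)C2=CC[C@@H]2[C@@H]3[C@@](C)(CC(=O)[C@]23C(=O)O[C@H]2O[C@H]23)[C@@H]1C | target

Total step count: 26.
Longest linear sequence: 24 steps (steps 3–26, from mesaconic acid).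

Steps most likely to fail

Step 7. The diene carries a cis substituent on its disubstituted terminus and the dienophile is β,β-disubstituted, so cycloaddition under the mild copper catalyst may be too slow, letting isomerisation or oligomerisation of 5 take over, or may show weak endo and facial control. The fallback replaces catalyst control by auxiliary control with a stronger Lewis acid. It sets out from 9: acylation of the lithium salt of (S)-4-benzyloxazolidin-2-one with the mixed pivalic anhydride of 9 (THF, −78 °C) should give the chiral imide tert-butyl (2E)-4-[(4S)-4-benzyl-2-oxo-1,3-oxazolidin-3-yl]-2-methyl-4-oxobut-2-enoate F1. With Et2AlCl (1.4 equiv, CH2Cl2, −78 to −30 °C) the cationic aluminium chelate forms, its benzyl group blocks the Re face at C10, and cycloaddition with 5 should give the auxiliary-bearing ring A adduct F2. NaBH4 in THF/H2O then removes the auxiliary and the route is rejoined at 13.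

Step 19. Bromoacetal 30 is a sluggish electrophile, and at the temperature it needs the enolate may instead undergo O-alkylation, retro-Claisen cleavage or proton transfer to the C4 phosphonate. The fallback moves the slow alkylation to a simple malonate and forms the C12–C13 bond by a decarboxylative Claisen condensation. It sets out from 26. tert-Butyl methyl malonate is alkylated with 30 (NaH, NaI, DMF, 80 °C) to give 1-tert-butyl 3-methyl 2-(2,2-dimethoxyethyl)propanedioate F3, and LiOH (1 equiv, THF/H2O) cleaves only the methyl ester to give 3-tert-butoxy-2-(2,2-dimethoxyethyl)-3-oxopropanoic acid F4. Acid 26 is activated with 1,1'-carbonyldiimidazole (THF, rt) as the acyl imidazole of 26 F5, which is treated with the magnesium salt of F4 (Mg(OEt)2, THF, rt to 40 °C). C-acylation and loss of CO2 should give the alkylated β-keto ester, and the route is rejoined at 31.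

Step 23. The Michael closure may show poor facial selectivity at C13: a hydrogen-bonded or chelated enolate places the ester equatorial, and the resulting C13 epimer cannot be corrected once the olefination has occurred. The fallback locks C16 and C14–C15 into the lactone ring before the double ring closure. It sets out from 35. Anhydrous CF3CO2H in CH2Cl2 at 0 °C cleaves the tert-butyl ester and lets the acid capture the oxocarbenium ion of the acetal, giving the enal that carries a 2-acyl-5-methoxy-γ-butyrolactone on the C9 arm F6. In its metal-free enolate (Cs2CO3, MeCN) the lactone carbonyl cannot turn away from the enolate oxygen, so the dipoles are opposed only when C16 lies cis to C11, the geometry that delivers C16 axial in the chair closure. The same Michael/olefination sequence should give the tetracyclic spiro 5-methoxy-γ-lactone F7, and aqueous CF3CO2H hydrolyses its methyl acetal, so the route is rejoined at 39.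

Further compounds

F1 | step 7 | tert-butyl (2E)-4-[(4S)-4-benzyl-2-oxo-1,3-oxazolidin-3-yl]-2-methyl-4-oxobut-2-enoate | CC(C)(C)OC(=O)/C(C)=C/C(=O)N1[C@@H](Cc2ccccc2)COC1=O
F2 | step 7 | ring A Diels–Alder adduct carrying the (S)-4-benzyloxazolidinone on C1 | C1=C[C@]2(COC(=O)C2)[C@H](C(=O)N3[C@@H](Cc4ccccc4)COC3=O)[C@@](C)(C(=O)OC(C)(C)C)[C@@H]1C
F3 | step 19 | 1-tert-butyl 3-methyl 2-(2,2-dimethoxyethyl)propanedioate | COC(=O)C(CC(OC)OC)C(=O)OC(C)(C)C
F4 | step 19 | 3-tert-butoxy-2-(2,2-dimethoxyethyl)-3-oxopropanoic acid | OC(=O)C(CC(OC)OC)C(=O)OC(C)(C)C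
F5 | step 19 | acyl imidazole of 26 | CC(=O)O[C@@H]1C[C@]2(COC(=O)C2P(=O)(OCC)OCC)[C@H](CO[Si](c3ccccc3)(c3ccccc3)C(C)(C)C)[C@@](C)(CC(=O)n4ccnc4)[C@@H]1C
F6 | step 23 | (E)-enal with a 2-acyl-5-methoxy-γ-butyrolactone on the C9 arm | CC(=O)O[C@@H]1C[C@]2(COC(=O)C2P(=O)(OCC)OCC)[C@H](/C=C/C=O)[C@@](C)(CC(=O)C4CC(OC)OC4=O)[C@@H]1C
F7 | step 23 | tetracyclic spiro 5-methoxy-γ-lactone | CC(=O)O[C@@H]1C[C@@]23COC(=O)C2=CC[C@@H]2[C@@H]3[C@@](C)(CC(=O)[C@]23C(=O)OC(OC)C3)[C@@H]1C
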